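The earlier runs and the new flask are calculated from invented constants.

Read the ring peak as a fall towards a plateau p, since in both earlier runs the last reading stands well above zero.

| setting | west | east | spring | dusk | dawn |
|---|---|---|---|---|---|
| starting material | 0.046 M | 0.10 M | 0.069 M | 0.069 M | 0.069 M |
| temperature | 65 °C | 85 °C | 100 °C | 70 °C |  |
| remark | run made earlier | run made earlier |  |  | at 100 °C until 8.0 min, from then on at 70 °C |
| time |  |  | 40 min | 40 min | 40 min |

| west: time / min | west: ring / % | east: time / min | east: ring / % |
|---|---|---|---|
| 15.0 | 60.4 | 10.0 | 30.5 |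
| 50.0 | 27.0 | 30.0 | 25.8 |
| 80.0 | 16.5 | 50.0 | 28.0 |
| 240 | 13.2 | 80.0 | 27.9 |

(each reading ± 1 percentage point)



1. which flask leads in amount of ring, in percent of the starting material charged ("all alike" within 1.5 percentage points) (spring / dusk / dawn / all alike)
2. how much ring is there at the end, in percent of the starting material charged: spring
3. how much ring is there at the end, in percent of the starting material charged: dusk
4. how much ring is there at the end, in percent of the starting material charged: dawn

We assume that the charge becomes ring at once and that ring then equilibrates with a partner we cannot see. The balance is dy/dt = −k(y − p), for y the ring in percent of the charge. So y = p + (s − p)e^(−Θ), where s is the height at the start of a stretch and Θ = k·t counts relaxation times, with e^(−Θ) the part of the gap still open.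

The last readings give K = (charge − p)/p: 6.58 at 65 °C and 2.58 at 85 °C. We take p as independent of concentration, which these runs cannot test. Running ln K against 1/T puts p at 42.2 % at 100 °C and 16.3 % at 70 °C.

The west decay gives k = 0.0409 min⁻¹. The first east reading gives roughly 0.332 min⁻¹, but it rests on a gap of 2.6 percentage points against a scatter of 1 point. On the same scale, k is 0.0707 min⁻¹ at 70 °C and 1.38 min⁻¹ at 100 °C.

Spring reaches Θ = 55.2, which is thermodynamic control, so we expect 42.2 % there. Dusk has Θ = 2.83 from the full charge, giving 21.2 %. On our reckoning dawn reaches its hot plateau, then spends 32.0 min cold, so Θ = 2.26, the cold relaxation times of dawn, giving 19.0 %. Θ by itself is not enough: dusk has the larger Θ, yet we put dawn lower, as s differs.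

The forecast, unlike our reckoning for spring and dawn, expected 96 % in spring, 26 % in dawn and 20 % in dusk, with spring leading, holding that “spring sits above its ceiling and barely converts”. The flasks give 43.7 % in spring, 22.2 % in dusk and 19.9 % in dawn, so spring leads.

    starting material → ring (k = 0.700 min⁻¹, Ea = 88.0 kJ mol⁻¹)
    2 starting material → open dimer (k = 0.450 L mol⁻¹ min⁻¹, Ea = 66.0 kJ mol⁻¹)
    starting material + ring → side product (k = 0.620 L mol⁻¹ min⁻¹, Ea = 78.0 kJ mol⁻¹)
    ring ⇌ isomer of the product (K = 4.70, k = 0.0530 min⁻¹, Ea = 91.0 kJ mol⁻¹, ΔH = −50.0 kJ mol⁻¹)
    (constants at 70 °C)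

The partner in spring is isomer of the product: without the passing of ring into it, both ways, spring would hold 93.6 % of ring rather than 43.7 %. Dawn stood at 43.7 % after 8.00 min, and our Θ carries that to 19.2 %. The neighbour flask, dawn stopped at 10 min, has Θ = 0.141, which gives 40.1 %; computed, it holds 40.4 %.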